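Remark on the chemistry (assumption): atoms are called by their locants in the target chroman (O1, C2, C3, C4, C4a, C5–C8, C8a) in every intermediate, while systematic names use each compound's own numbering; stereocentres that are created and erased inside the route (C4a of 13, the alkene geometry of 14, C8/C8a/sulfur of 17, C8a of 18) are left undefined.

## Structural features

The target is a 3,4-dihydro-2H-chromene: a phenolic benzene ring (ring A: C4a, C5–C8, C8a, hydroxyl on C5) fused along C4a–C8a to a dihydropyran ring (O1, C2, C3, C4). C2 carries a methyl group and C4 carries a 4,5-dimethoxynaphthalen-1-yl group, so C4 is a doubly benzylic methine wedged between the C5 hydroxyl and the peri hydrogen of the naphthalene. The two stereocentres, C2 (R) and C4 (S), are 1,3-related across the C3 methylene and stand trans on the pyran ring. The fragile parts are the two electron-rich arenes (a resorcinol-type ring A and a 1,8-dimethoxynaphthalene), which are easily oxidised or attacked by electrophiles, and the ionisable C4 centre; the two aryl methyl ethers must survive while the C5 phenol ends free. The real difficulty is the contiguous 1,2,3-substitution of ring A (O on C5, the hindered C4 branch on C4a, O1 on C8a) combined with the trans-2,4 relationship, because face-selective reductions of six-membered rings normally give the cis arrangement. The key step uses the fact that O–C5–C4a–C8a–O is the oxygen pattern of a β-keto ester and that the oxygen on C8a is also the oxygen on C2. C8a, C4a, C4, C3, C2 and O1 can therefore be the ring of a δ-lactone, C5 and C6 an acetyl group on its α-carbon, and only C7 and C8 have to be added to fold ring A.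

## Logic of the disconnections

22 to 21. The O1–C2 bond is cut. Once the pyran is opened the two ring-A oxygens flanking C4a become equivalent by rotation about C4–C4a, so no differentiation is needed, and the ether can be re-formed with inversion at C2. The trans-2,4 ring relationship is thereby translated into a (1S,3S) open-chain array, which corresponds to a cis-4,6 relationship in a six-membered lactone. The forward step must be a clean SN2 closure by a phenol on a secondary carbinol without elimination.

21 to 15 and 16. The bonds C6–C7 and C8–C8a are cut and, in the retron, O1 is rejoined to C8a. The reason is the β-keto ester pattern of ring A, with the ester alkoxy oxygen being O1 of the side chain; C7 and C8 come from an alkyne equivalent. Ring A disappears and both stereocentres end up in one small ring. The forward step must achieve cycloaddition at a fully substituted ketene acetal terminus, aromatisation of the masked alkyne, and collapse of the C8a ketal by O1–C8a cleavage and not by loss of the silyloxy group.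

15 to 13. Two O–Si bonds are cut; 15 is the double enol derivative of 13. The forward step must silylate both oxygens, and it is made to do so differentially: a robust silyl group on the C5 oxygen and a labile one on the C8a oxygen. The ketal can then be unmasked first and alone in the key step.

13 to 10 and 11. The C4a–C5 bond is cut, since C5 and C6 are an acetyl unit on the lactone α-carbon. This leaves a simple lactone. The forward step must be C-acylation without O-acylation or double acylation.

10 to 9. The C4–H and C4a–H bonds are removed, giving the C4=C4a alkene. The reason is that C4 can be set relative to C2 by hydrogenation of a ring alkene, which should give cis; a cis-4,6 lactone with a 6S methyl carbinol leads to (1S,3S) in 21 and, after inversion, to (2R,4S) in 22. The demand is hydrogen delivery to the face opposite the C2 methyl group.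

9 to 8, and 8 to 6 and 7. The C4=C4a double bond (olefination) and the O1–C8a ester bond are cut, so C8a and C4a come from a phosphonoacetate. The demand is that the intramolecular olefination of an aryl ketone outruns β-elimination of the acyloxy group.

6 to 2 and 4. The bond between C4 and the naphthalene is cut at the ketone stage. The nucleophile must sit at C4 of the naphthalene; direct deprotonation of 1 would metalate ortho to a methoxy group, so the route goes through bromide 2 and its lithium exchange product 5. The electrophile must accept one aryl group only; an ester would add two, so the N-methoxy-N-methylamide 4 is used.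

2 to 1 and 4 to 3. A C–Br bond and an amide C–N bond are cut, arriving at commercial 1 and 3; 7, 11 and 16 are commercial as well.

## Other disconnections considered

Alternative 1: The cut removes C4a–C8a, C5–C6 and C7–C8, so ring A and the pyran ring fall away together. The target is traced to the open-chain diyne A2 (an ynol ether on the C2 oxygen, an alkynylboronate on C4) and acetylene A3. In the forward sense CpCo(CO)2 (or Cp*RuCl(cod)) would couple the two tethered alkynes and insert A3 to give the silyl- and boryl-substituted chroman A1; oxidation of the C5–B bond and protodesilylation at C8 would follow.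
- In its favour: three C–C bonds and two rings in one step, which is better than the chosen key step (two bonds, one ring). The tether fixes the regiochemistry, boron marks C5 for the hydroxyl, and both stereocentres enter with their final configuration, so no inversion at C2 is needed.
- Against it here: A2 holds a secondary-alkyl ynol ether, a class prone to thermal retro-ene fragmentation in the temperature range such cyclotrimerisations usually need, next to a hydrolytically labile alkynylboronate. A3 can also trimerise with itself. The propargylic, benzylic C4 centre of A2 must be made in an open chain without a ring to relay configuration from C2.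
- Comparison: structurally both plans build ring A last on a fragment already holding C2 and C4, and in neither does the key step create a stereocentre (equal). Mechanistically the metal-mediated closure avoids the ketal-collapse question of the chosen plan but is more exposed to substrate decomposition. In step economy it needs two steps after the key step against one, and a longer, less secure preparation of A2 than the lactone route to 15.

Alternative 2: The cut removes O1–C2 and C3–C4 and keeps ring A. The target goes back to the racemic benzhydrol A5 and the acetone-derived enamide A7. A chiral phosphoric acid, for example 3,3'-bis(2,4,6-triisopropylphenyl)-1,1'-binaphthyl-2,2'-diyl hydrogen phosphate (the enantiomer that gives the 4S adduct), would dehydrate A5 to the ortho-quinone methide A6 and steer its inverse-demand oxa-Diels–Alder reaction with A7 to the N,O-ketal A4. Replacement of the acetamido group by hydrogen and debenzylation would finish the synthesis.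
- In its favour: the highest convergence, catalytic control of C4 from racemic material, and the shortest access to a compound holding all carbons of the target. On convergence and on step count up to the key intermediate it is better than the chosen plan.
- Against it here: C2 is formed as a ketal carbon, and removal of the acetamido group must pass through a trigonal C2, which erases the C2 configuration set in the key step. Hydride delivery or hydrogenation anti to the C4 aryl group would then be expected to place the methyl group cis to it, the opposite of what this trans target needs. The peri-hindered naphthyl group on the methide carbon is an unproven demand on the catalyst pocket, and ring A needs a benzyl group to tell its two oxygens apart.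
- Comparison: structurally it keeps ring A and builds the heterocycle, the reverse of the chosen plan. Mechanistically it offers catalyst control of absolute configuration at C4 (its strength), whereas the chosen plan's hydrogenation plus invertive closure is the more secure way to the trans-2,4 relationship. It is shorter before the key step, but needs two steps after it with an open diastereoselectivity question, against one well-defined step.

Alternative 3: The cut removes C4a–C5 and C8–C8a (C5–C6 is broken and re-formed on the way). Ring A comes from cyclobutenone A9 (C5 to C8) and the siloxyalkyne A10 (C4a, C8a and the whole side chain). On heating, A9 would open to vinylketene A11, which would add A10 in a [2+2] cycloaddition; 4π-electrocyclic opening, 6π-electrocyclic closure and tautomerisation would give the resorcinol monosilyl ether A8. Removal of the secondary silyl ether, invertive Mitsunobu closure and desilylation of the phenol would follow.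
- In its favour: a neutral, purely pericyclic cascade whose regiochemistry is fixed by the polarity of the ynol ether. There is no ketal collapse and no acidic by-product, so on the fate of the ring-A oxygens it is more predictable than the chosen key step. The (1S,3S) array and the invertive closure are the same as in the chosen plan (equal).
- Against it here: parent A9 is volatile and polymerises readily. A10 has its C4 stereocentre propargylic and benzylic, and its 1,3-relationship to the carbinol must be set in an open chain. The differentiated oxygens of A8 bring nothing here, because the two phenols of 21 are equivalent.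
- Comparison: both plans fold ring A from a four-carbon and a two-carbon partner by cycloaddition, but the chosen plan draws its four carbons from a lactone that already fixes C2 and C4 in a ring, which makes stereocontrol simpler. In step economy there are three steps after the key step against one, and a longer approach to A10 than to 15.

Key step: step 9

## Route

Step 1
Reactants: 1 1,8-dimethoxynaphthalene
Product: 2 4-bromo-1,8-dimethoxynaphthalene
Conditions: NBS (1.0 equiv), MeCN, 0 °C → rt
Reagents that add atoms: N-bromosuccinimide, O=C1CCC(=O)N1Br
Why: Electrophilic aromatic bromination; the position para to a methoxy group (C4 of the naphthalene) is the most activated and least hindered site, and one equivalent of reagent at low temperature should stop at the monobromide.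

Step 2
Reactants: 3 ethyl (S)-3-hydroxybutanoate
Product: 4 (S)-3-hydroxy-N-methoxy-N-methylbutanamide
Conditions: MeNH(OMe)·HCl (1.5 equiv), i-PrMgCl (4 equiv), THF, −20 → 0 °C; aq NH4Cl
Reagents that add atoms: N,O-dimethylhydroxylamine hydrochloride, CNOC.Cl
Why: Aminolysis of the ester by the magnesium amide of N,O-dimethylhydroxylamine (Weinreb amide formation); the carbinol centre is not involved and the magnesium alkoxide formed in the flask is inert.

Step 3
Reactants: 2 4-bromo-1,8-dimethoxynaphthalene; 4 (S)-3-hydroxy-N-methoxy-N-methylbutanamide
Product: 6 (S)-1-(4,5-dimethoxynaphthalen-1-yl)-3-hydroxybutan-1-one, via aryllithium 5 (not isolated)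
Conditions: 2 (1.3 equiv), n-BuLi (1.3 equiv), THF, −78 °C; add to 4 pre-treated with i-PrMgCl (1.0 equiv), THF, −78 → 0 °C; aq NH4Cl
Reagents that add atoms: none
Why: Bromine–lithium exchange places the metal exactly where the bromine was, whereas direct deprotonation of 1 would metalate ortho to a methoxy group. In the Weinreb ketone synthesis the chelated tetrahedral adduct survives until the quench, so only one aryl group is transferred; the hydroxyl is masked as its magnesium alkoxide and does not consume 5.

Step 4
Reactants: 6 (S)-1-(4,5-dimethoxynaphthalen-1-yl)-3-hydroxybutan-1-one; 7 2-(diethoxyphosphoryl)acetic acid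
Product: 8 (S)-4-(4,5-dimethoxynaphthalen-1-yl)-4-oxobutan-2-yl 2-(diethoxyphosphoryl)acetate
Conditions: DCC (1.2 equiv), 4-(dimethylamino)pyridine (cat.), CH2Cl2, 0 °C → rt
Reagents that add atoms: none
Why: Steglich esterification of the secondary alcohol under nearly neutral conditions, which should avoid dehydration of the β-hydroxy ketone; the carbinol configuration is retained because only the O–H bond reacts.

Step 5
Reactants: 8 (S)-4-(4,5-dimethoxynaphthalen-1-yl)-4-oxobutan-2-yl 2-(diethoxyphosphoryl)acetate
Product: 9 (S)-4-(4,5-dimethoxynaphthalen-1-yl)-6-methyl-5,6-dihydro-2H-pyran-2-one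
Conditions: LiCl, DBU, MeCN, rt
Reagents that add atoms: none
Why: Intramolecular Horner–Wadsworth–Emmons olefination: the lithium-chelated phosphonate is deprotonated by the amidine base and the carbanion closes onto the aryl ketone to form the C4=C4a bond in a six-membered ring; the mild base is chosen to disfavour β-elimination of the acyloxy group.

Step 6
Reactants: 9 (S)-4-(4,5-dimethoxynaphthalen-1-yl)-6-methyl-5,6-dihydro-2H-pyran-2-one
Product: 10 (4R,6S)-4-(4,5-dimethoxynaphthalen-1-yl)-6-methyltetrahydro-2H-pyran-2-one
Conditions: H2 (1 atm), 10% Pd/C, EtOAc, rt
Reagents that add atoms: none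
Why: Heterogeneous catalytic hydrogenation should deliver both hydrogens to the face of the half-chair opposite the C2 methyl group, so the aryl group at the new C4 stereocentre ends cis to the methyl group, the usual outcome for 4,6-disubstituted 5,6-dihydropyran-2-ones.

Step 7
Reactants: 10 (4R,6S)-4-(4,5-dimethoxynaphthalen-1-yl)-6-methyltetrahydro-2H-pyran-2-one; 11 N-methoxy-N-methylacetamide
Product: 13 (4R,6S)-3-acetyl-4-(4,5-dimethoxynaphthalen-1-yl)-6-methyltetrahydro-2H-pyran-2-one (C4a epimers interconverting through the enol), via lithium enolate 12 (not isolated)
Conditions: LiN(i-Pr)2 (1.15 equiv), THF, −78 °C; 11 (1.5 equiv), −78 → 0 °C; aq NH4Cl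
Reagents that add atoms: none
Why: Crossed Claisen-type C-acylation of a lactone lithium enolate by a Weinreb amide; the chelated tetrahedral adduct should persist until the quench, which suppresses proton transfer to unreacted enolate, double acylation and O-acylation. The configuration at C4a is of no consequence because that carbon becomes trigonal in the next step.

Step 8
Reactants: 13 (4R,6S)-3-acetyl-4-(4,5-dimethoxynaphthalen-1-yl)-6-methyltetrahydro-2H-pyran-2-one
Product: 15 tert-butyl({1-[(4S,6S)-4-(4,5-dimethoxynaphthalen-1-yl)-6-methyl-2-(trimethylsilyloxy)-5,6-dihydro-4H-pyran-3-yl]ethenyl}oxy)dimethylsilane, via enol silyl ether 14 (not isolated)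
Conditions: TBSOTf (1.05 equiv), Et3N (4 equiv), Et2O, 0 °C; then TMSOTf (1.3 equiv), 0 °C → rt; decant from Et3NH·OTf, concentrate under argon, use crude
Reagents that add atoms: tert-butyldimethylsilyl trifluoromethanesulfonate, CC(C)(C)[Si](C)(C)OS(=O)(=O)C(F)(F)F; trimethylsilyl trifluoromethanesulfonate, C[Si](C)(C)OS(=O)(=O)C(F)(F)F
Why: Soft enolisation with silyl triflate and tertiary amine, the standard conversion of β-dicarbonyl compounds into 1,3-bis(silyloxy)-1,3-dienes: the first triflate silylates the enol oxygen of the acetyl group (the C5 oxygen) to give 14, the second silylates the lactone carbonyl oxygen while the amine removes a C6 proton. The order of addition puts the robust silyl group on the C5 oxygen and the labile one on the future ketal oxygen at C8a.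

Step 9
Reactants: 15 tert-butyl({1-[(4S,6S)-4-(4,5-dimethoxynaphthalen-1-yl)-6-methyl-2-(trimethylsilyloxy)-5,6-dihydro-4H-pyran-3-yl]ethenyl}oxy)dimethylsilane; 16 phenyl vinyl sulfoxide
Product: 21 2-[(1S,3S)-1-(4,5-dimethoxynaphthalen-1-yl)-3-hydroxybutyl]benzene-1,3-diol, via sulfinyl cycloadduct 17 (not isolated), via cyclohexadiene silyl ketal 18 (not isolated), via cyclohexadienone 19 (not isolated), via aryl silyl ether 20 (not isolated)
Conditions: 16 (1.5 equiv), Et3N (0.2 equiv), toluene, 110 °C, sealed tube; cool, K2CO3 (cat.), MeOH, 0 °C → rt; then Bu4NF, THF, 0 °C → rt; aq NH4Cl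
Reagents that add atoms: none
Why: A Diels–Alder reaction of normal electron demand between the 1,1,3-trioxygenated diene 15 and the electron-poor alkene 16, probably asynchronous with the nucleophilic C6 terminus bonding first to the unsubstituted carbon of 16 (C7) and C8a then closing onto the sulfinyl-bearing carbon (C8), should give 17; ring A is thus closed as a six-membered carbocycle by intermolecular [4+2] annulation onto the C4a–C8a edge of the existing oxygen heterocycle. At the reaction temperature 17 should lose benzenesulfenic acid by sulfoxide syn-elimination through a C7 hydrogen, the only β-hydrogens present, to give 18. Methanolysis then cleaves the trimethylsilyl–oxygen bond of the mixed ketal, the C8a oxyanion expels O1 (retro-hemiketalisation), and the cross-conjugated dienone 19, the keto tautomer of a phenol, enolises to 20, from which fluoride removes the aryl silyl group to give 21. The closest known reaction type is the cycloaddition–aromatisation of 1-alkoxy-1,3-bis(silyloxy)-1,3-dienes derived from β-keto esters with alkynes or alkyne equivalents to give resorcinols, in which the alkoxy group is the one expelled. The stereocentres formed at C8, C8a and sulfur are transient and all erased, so no new stereocentre needs control, and C2 and C4 are untouched because the bond that breaks is O1–C8a and not O1–C2. The selectivity required is cleavage of O1–C8a in preference to loss of silanolate from C8a, which would aromatise with the pyran ring intact and the wrong, cis relationship. It is secured by placing the labile trimethylsilyl group on the ketal oxygen and the robust tert-butyldimethylsilyl group on the C5 oxygen, so that unmasking starts at C8a while the C5 enol ether cannot yet form an enolate that could push silanolate out, by using nucleophiles that attack silicon and do not ionise the C8a–OSi bond, and by buffering the sulfenic acid with amine during the thermal stage.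

Step 10
Reactants: 21 2-[(1S,3S)-1-(4,5-dimethoxynaphthalen-1-yl)-3-hydroxybutyl]benzene-1,3-diol
Product: 22 (2R,4S)-4-(4,5-dimethoxynaphthalen-1-yl)-2-methyl-3,4-dihydro-2H-chromen-5-ol (cladonaphchrom A)
Conditions: PPh3 (1.5 equiv), diisopropyl azodicarboxylate (1.5 equiv), THF (0.02 M), 0 °C → rt
Reagents that add atoms: none
Why: Intramolecular Mitsunobu etherification: the secondary alcohol is activated by the phosphine–azodicarboxylate pair and displaced by a phenol oxygen in a six-membered SN2 closure with inversion, turning the (S)-carbinol into (R)-C2 and giving the trans-2,4 chroman. The two phenols are interchanged by rotation about C4–C4a, so either gives the same product and the unused one becomes the C5 hydroxyl.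

## Compound list

1 | 1,8-dimethoxynaphthalene | COc1cccc2cccc(OC)c12 | starting material
2 | 4-bromo-1,8-dimethoxynaphthalene | COc1cccc2c(Br)ccc(OC)c12 | intermediate
3 | ethyl (S)-3-hydroxybutanoate | CCOC(=O)C[C@H](C)O | starting material
4 | (S)-3-hydroxy-N-methoxy-N-methylbutanamide | CON(C)C(=O)C[C@H](C)O | intermediate
5 | (4,5-dimethoxynaphthalen-1-yl)lithium | [Li]c1ccc(OC)c2c(OC)cccc12 | intermediate (not isolated)
6 | (S)-1-(4,5-dimethoxynaphthalen-1-yl)-3-hydroxybutan-1-one | COc1cccc2c(C(=O)C[C@H](C)O)ccc(OC)c12 | intermediate
7 | 2-(diethoxyphosphoryl)acetic acid (diethylphosphonoacetic acid) | CCOP(=O)(CC(=O)O)OCC | starting material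
8 | (S)-4-(4,5-dimethoxynaphthalen-1-yl)-4-oxobutan-2-yl 2-(diethoxyphosphoryl)acetate | COc1cccc2c(C(=O)C[C@H](C)OC(=O)CP(=O)(OCC)OCC)ccc(OC)c12 | intermediate
9 | (S)-4-(4,5-dimethoxynaphthalen-1-yl)-6-methyl-5,6-dihydro-2H-pyran-2-one | COc1cccc2c(C3=CC(=O)O[C@@H](C)C3)ccc(OC)c12 | intermediate
10 | (4R,6S)-4-(4,5-dimethoxynaphthalen-1-yl)-6-methyltetrahydro-2H-pyran-2-one | COc1cccc2c([C@@H]3C[C@H](C)OC(=O)C3)ccc(OC)c12 | intermediate
11 | N-methoxy-N-methylacetamide | CON(C)C(C)=O | starting material
12 | lithium (4R,6S)-4-(4,5-dimethoxynaphthalen-1-yl)-6-methyl-5,6-dihydro-4H-pyran-2-olate (lithium enolate of 10) | COc1cccc2c([C@@H]3C[C@H](C)OC(O[Li])=C3)ccc(OC)c12 | intermediate (not isolated)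
13 | (4R,6S)-3-acetyl-4-(4,5-dimethoxynaphthalen-1-yl)-6-methyltetrahydro-2H-pyran-2-one (C3 of the lactone undefined) | COc1cccc2c([C@@H]3C[C@H](C)OC(=O)C3C(C)=O)ccc(OC)c12 | intermediate
14 | (4S,6S)-3-[1-(tert-butyldimethylsilyloxy)ethylidene]-4-(4,5-dimethoxynaphthalen-1-yl)-6-methyltetrahydro-2H-pyran-2-one (alkene geometry undefined) | COc1cccc2c([C@@H]3C[C@H](C)OC(=O)C3=C(C)O[Si](C)(C)C(C)(C)C)ccc(OC)c12 | intermediate (not isolated)
15 | tert-butyl({1-[(4S,6S)-4-(4,5-dimethoxynaphthalen-1-yl)-6-methyl-2-(trimethylsilyloxy)-5,6-dihydro-4H-pyran-3-yl]ethenyl}oxy)dimethylsilane | COc1cccc2c([C@@H]3C[C@H](C)OC(O[Si](C)(C)C)=C3C(=C)O[Si](C)(C)C(C)(C)C)ccc(OC)c12 | intermediate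
16 | phenyl vinyl sulfoxide | C=CS(=O)c1ccccc1 | starting material
17 | (2S,4S)-5-(tert-butyldimethylsilyloxy)-4-(4,5-dimethoxynaphthalen-1-yl)-2-methyl-8-(phenylsulfinyl)-8a-(trimethylsilyloxy)-3,4,6,7,8,8a-hexahydro-2H-chromene (C8, C8a and sulfur undefined) | COc1cccc2c([C@@H]3C[C@H](C)OC4(O[Si](C)(C)C)C(S(=O)c5ccccc5)CCC(O[Si](C)(C)C(C)(C)C)=C34)ccc(OC)c12 | intermediate (not isolated)
18 | (2S,4S)-5-(tert-butyldimethylsilyloxy)-4-(4,5-dimethoxynaphthalen-1-yl)-2-methyl-8a-(trimethylsilyloxy)-3,4,6,8a-tetrahydro-2H-chromene (C8a undefined) | COc1cccc2c([C@@H]3C[C@H](C)OC4(O[Si](C)(C)C)C=CCC(O[Si](C)(C)C(C)(C)C)=C34)ccc(OC)c12 | intermediate (not isolated)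
19 | 3-(tert-butyldimethylsilyloxy)-2-[(1S,3S)-1-(4,5-dimethoxynaphthalen-1-yl)-3-hydroxybutyl]cyclohexa-2,5-dien-1-one | COc1cccc2c([C@@H](C3=C(O[Si](C)(C)C(C)(C)C)CC=CC3=O)C[C@H](C)O)ccc(OC)c12 | intermediate (not isolated)
20 | 3-(tert-butyldimethylsilyloxy)-2-[(1S,3S)-1-(4,5-dimethoxynaphthalen-1-yl)-3-hydroxybutyl]phenol | COc1cccc2c([C@@H](c3c(O)cccc3O[Si](C)(C)C(C)(C)C)C[C@H](C)O)ccc(OC)c12 | intermediate (not isolated)
21 | 2-[(1S,3S)-1-(4,5-dimethoxynaphthalen-1-yl)-3-hydroxybutyl]benzene-1,3-diol | COc1cccc2c([C@@H](c3c(O)cccc3O)C[C@H](C)O)ccc(OC)c12 | intermediate
22 | (2R,4S)-4-(4,5-dimethoxynaphthalen-1-yl)-2-methyl-3,4-dihydro-2H-chromen-5-ol (cladonaphchrom A) | COc1cccc2c([C@@H]3C[C@@H](C)Oc4cccc(O)c43)ccc(OC)c12 | target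

## Step count and least certain steps

Total: 10 steps. Longest linear sequence: 9 steps (3 → 4 → 6 → 8 → 9 → 10 → 13 → 15 → 21 → 22; the branch 1 → 2 joins at step 3 and is of the same length).

Step 9 (key step). The cycloaddition may be slow, because the dienophile is only moderately activated and must bond to a fully substituted ketene acetal carbon; thermal or protic degradation of the diene, or sulfenylation of the electron-rich rings by the sulfenic acid, could then outrun ring formation. A second failure mode is expulsion of silanolate instead of O1 from C8a, which would close the pyran with retention at C2 and lead into the 2,4-cis series. Fallback, setting out from 15 and returning at 21: replace the masked alkyne by a true alkyne with a traceless activating group. 15 and methyl propiolate should combine at lower temperature with the same orientation (C6 to the unsubstituted alkyne carbon, C8a to the ester-bearing one). The adduct is already at the arene oxidation level, so the same methanolysis and fluoride treatment should give methyl 2,4-dihydroxy-3-[(1S,3S)-1-(4,5-dimethoxynaphthalen-1-yl)-3-hydroxybutyl]benzoate F1. Saponification with aqueous NaOH should give 2,4-dihydroxy-3-[(1S,3S)-1-(4,5-dimethoxynaphthalen-1-yl)-3-hydroxybutyl]benzoic acid F2, a β-resorcylic acid that should lose carbon dioxide on heating in aqueous solution to give 21. This costs two more steps but needs no sulfoxide elimination and releases no sulfenic acid.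

Step 8. The second, more demanding enolisation (ketene acetal formation) may stay incomplete, or the very moisture-sensitive diene may hydrolyse during handling. Fallback, setting out from 13 and returning at 15 (F0: no new compound): separate the two events and change from amine-mediated soft enolisation to kinetic deprotonation. 14 is isolated after the first silylation, C6 is deprotonated with LiN(i-Pr)2 in THF at −78 °C, and the extended enolate is trapped on oxygen with Me3SiCl.

Step 7. The hindered enolate, flanked by the C4 aryl group, may add slowly to the amide while proton exchange with the acetyl group of 11 quenches it, leaving 10 unchanged. Fallback, setting out from 10 and returning at 13: introduce the acetyl group in two stages through an aldol reaction. Enolate 12 and acetaldehyde should give (4R,6S)-4-(4,5-dimethoxynaphthalen-1-yl)-3-(1-hydroxyethyl)-6-methyltetrahydro-2H-pyran-2-one F3, and Dess–Martin oxidation of the secondary alcohol should give 13.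

Step 5. Base-induced β-elimination of the phosphonoacetate from the β-acyloxy ketone (through the ketone enolate) may compete with olefination, and closure onto the peri-hindered aryl ketone may be slow. Fallback, setting out from 6 and returning at 9 (it bypasses steps 4 and 5): olefination under neutral conditions with ketenylidenetriphenylphosphorane, Ph3P=C=C=O. The hydroxyl of 6 should add to the ketene to give the ester-stabilised ylide (S)-4-(4,5-dimethoxynaphthalen-1-yl)-4-oxobutan-2-yl 2-(triphenyl-λ5-phosphanylidene)acetate F4, which should close by intramolecular Wittig reaction in refluxing toluene.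

Step 6. Facial selectivity may be poor, because the twisted, bulky naphthyl group on the alkene could override the small bias of the remote methyl group; prolonged exposure could also begin to reduce the naphthalene. Fallback, setting out from 9 and returning at 10 (F0: no new compound): conjugate hydride addition under ligand control in place of surface hydrogenation. Copper hydride would be generated from Cu(OAc)2, a chiral bisphosphine such as 5,5'-bis[bis(3,5-di-tert-butyl-4-methoxyphenyl)phosphino]-4,4'-bi-1,3-benzodioxole (the enantiomer matched to the cis product to be selected) and polymethylhydrosiloxane with tert-butanol in toluene.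

## Further compounds

F1 | step 9 | methyl 2,4-dihydroxy-3-[(1S,3S)-1-(4,5-dimethoxynaphthalen-1-yl)-3-hydroxybutyl]benzoate | COc1cccc2c([C@@H](c3c(O)ccc(C(=O)OC)c3O)C[C@H](C)O)ccc(OC)c12
F2 | step 9 | 2,4-dihydroxy-3-[(1S,3S)-1-(4,5-dimethoxynaphthalen-1-yl)-3-hydroxybutyl]benzoic acid | COc1cccc2c([C@@H](c3c(O)ccc(C(=O)O)c3O)C[C@H](C)O)ccc(OC)c12
F0 | step 8 | none | none
F3 | step 7 | (4R,6S)-4-(4,5-dimethoxynaphthalen-1-yl)-3-(1-hydroxyethyl)-6-methyltetrahydro-2H-pyran-2-one | COc1cccc2c([C@@H]3C[C@H](C)OC(=O)C3C(C)O)ccc(OC)c12
F4 | step 5 | (S)-4-(4,5-dimethoxynaphthalen-1-yl)-4-oxobutan-2-yl 2-(triphenyl-λ5-phosphanylidene)acetate | COc1cccc2c(C(=O)C[C@H](C)OC(=O)C=P(c3ccccc3)(c3ccccc3)c3ccccc3)ccc(OC)c12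
F0 | step 6 | none | none
A1 | alternative 1 | (2R,4S)-8-(tert-butyldimethylsilyl)-4-(4,5-dimethoxynaphthalen-1-yl)-2-methyl-5-(4,4,5,5-tetramethyl-1,3,2-dioxaborolan-2-yl)-3,4-dihydro-2H-chromene | COc1cccc2c([C@@H]3C[C@@H](C)Oc4c([Si](C)(C)C(C)(C)C)ccc(B5OC(C)(C)C(C)(C)O5)c43)ccc(OC)c12
A2 | alternative 1 | tert-butyl({[(2R,4R)-4-(4,5-dimethoxynaphthalen-1-yl)-6-(4,4,5,5-tetramethyl-1,3,2-dioxaborolan-2-yl)hex-5-yn-2-yl]oxy}ethynyl)dimethylsilane | COc1cccc2c([C@@H](C#CB3OC(C)(C)C(C)(C)O3)C[C@@H](C)OC#C[Si](C)(C)C(C)(C)C)ccc(OC)c12
A3 | alternative 1 | acetylene | C#C
A4 | alternative 2 | N-[(2R,4S)-5-(benzyloxy)-4-(4,5-dimethoxynaphthalen-1-yl)-2-methyl-3,4-dihydro-2H-chromen-2-yl]acetamide | COc1cccc2c([C@@H]3C[C@@](NC(C)=O)(C)Oc4cccc(OCc5ccccc5)c43)ccc(OC)c12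
A5 | alternative 2 | racemic 3-(benzyloxy)-2-[(4,5-dimethoxynaphthalen-1-yl)(hydroxy)methyl]phenol | COc1cccc2c(C(O)c3c(O)cccc3OCc3ccccc3)ccc(OC)c12
A6 | alternative 2 | 5-(benzyloxy)-6-[(4,5-dimethoxynaphthalen-1-yl)methylidene]cyclohexa-2,4-dien-1-one | COc1cccc2c(C=C3C(=O)C=CC=C3OCc3ccccc3)ccc(OC)c12
A7 | alternative 2 | N-(prop-1-en-2-yl)acetamide | CC(=C)NC(C)=O
A8 | alternative 3 | 2-[(1S,3S)-3-(tert-butyldimethylsilyloxy)-1-(4,5-dimethoxynaphthalen-1-yl)butyl]-3-(triisopropylsilyloxy)phenol | COc1cccc2c([C@@H](c3c(O)cccc3O[Si](C(C)C)(C(C)C)C(C)C)C[C@H](C)O[Si](C)(C)C(C)(C)C)ccc(OC)c12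
A9 | alternative 3 | cyclobut-2-en-1-one | O=C1C=CC1
A10 | alternative 3 | tert-butyl{[(2S,4S)-4-(4,5-dimethoxynaphthalen-1-yl)-6-(triisopropylsilyloxy)hex-5-yn-2-yl]oxy}dimethylsilane | COc1cccc2c([C@@H](C#CO[Si](C(C)C)(C(C)C)C(C)C)C[C@H](C)O[Si](C)(C)C(C)(C)C)ccc(OC)c12
A11 | alternative 3 | buta-1,3-dien-1-one (vinylketene) | C=CC=C=O
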